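Readings and results were computed with constants of no real substance; noise was put on by code.

The amounts in the flask are lopsided: 2.2 mM of free catalyst faces 0.80 M of substrate, so each catalyst has to turn over 364 times to use up the substrate. Coupling partner is the limiting reagent, its charge being smaller than the substrate's.

common to all: substrate 0.80 M
- summer: coupling partner 0.76 M (fed, over 80 min); free catalyst 1.1 mM; run made earlier; the fed solution adds 1.0 times the starting volume
- dawn: coupling partner 0.76 M (fed, over 80 min); free catalyst 1.7 mM; run made earlier; the fed solution adds 1.0 times the starting volume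
- midnight: coupling partner 1.5 M (fed, over 80 min); free catalyst 2.2 mM; run made earlier; the fed solution adds 1.0 times the starting volume
- flask: coupling partner 0.760 M (fed, over 80 min); free catalyst 2.2 mM; the fed solution adds 1.0 times the starting volume; time 3.0 d

| run | time / d | target / % | substrate / % | over-reaction product / % |
|---|---|---|---|---|
| summer | 0.625 | 9.3 | 87.8 | 0.6 |
| summer | 1.25 | 17.5 | 80.7 | 1.3 |
| summer | 1.67 | 21.8 | 76.0 | 4.4 |
| summer | 2.50 | 27.6 | 65.5 | 5.8 |
| summer | 3.00 | 29.1 | 59.1 | 8.2 |
| summer | 4.00 | 35.2 | 53.6 | 10.6 |
| dawn | 0.250 | 6.6 | 93.6 | 0 |
| dawn | 0.500 | 12.9 | 85.6 | 0.8 |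
| dawn | 0.833 | 20.4 | 78.0 | 0.7 |
| dawn | 1.25 | 25.4 | 71.7 | 2.8 |
| dawn | 2.00 | 33.0 | 59.6 | 5.1 |
| dawn | 4.00 | 45.6 | 42.3 | 12.0 |
| midnight | 0.250 | 8.2 | 91.5 | 0.8 |
| midnight | 0.500 | 21.5 | 80.3 | 2.8 |
| midnight | 1.04 | 30.8 | 64.0 | 5.9 |
| midnight | 2.08 | 41.6 | 41.4 | 16.7 |
| midnight | 4.00 | 45.9 | 21.1 | 31.6 |

(standard deviation of a reading: 1 percentage point)
- concentration of target at 3.0 d, in M
- concentration of substrate at 3.0 d, in M
- concentration of over-reaction product at 3.0 d, in M
- concentration of coupling partner at 3.0 d, in M
- every charge counts on the volume at the start, and the solution that is fed holds the whole dose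
- the numbers in the tables scatter by 1 percentage point (one standard deviation)

If every catalyst turns at the same pace, turnovers are counted by catalyst charge times time, not by the clock. My own reckoning therefore carries the matched time 3.88 d, the time at which the dawn run has had as many turnovers as the flask at its reading. The readings test this. The summer run at 3.00 d matches dawn at 1.94 d, and dawn's reading at 2.00 d shows 59.6% substrate against summer's 59.1%. Over-reaction product behaves otherwise. Summer holds 1.61 times dawn's share, about the catalyst ratio of 1.55, so at equal turnovers it grows with the clock.

For the flask, 3.88 d lies just short of dawn's last reading, so substrate should stand near 42.3%. Two extremes bracket the rest. If over-reaction counted turnovers, the flask would copy that reading, with 45.6% target and 12.0% over-reaction product. With no over-reaction, target would take the whole 57.7%. The flask lies between: dawn's share shrinks by the catalyst ratio to 9.27%, leaving 48.4% target. Coupling partner enters once for target and once more for over-reaction product, which leaves 29.5% of its charge. After the feed, these fractions scale to 0.400 M and 0.380 M.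

The forecast gave 0.17 M target, 0.18 M substrate, 0.05 M over-reaction product and 0.11 M coupling partner, reading that “Substrate loss is first order in A and about first order in catalyst”.

The flask gives 0.194 M, 0.171 M, 0.0355 M and 0.115 M: fractions of 48.4% target, 42.7% substrate, 8.89% over-reaction product and 30.3% coupling partner.

    substrate + free catalyst ⇌ catalyst intermediate A (K = 0.770 /M, k = 23.4 /M/h)
    coupling partner + catalyst intermediate A → catalyst intermediate B (k = 171 /M/h)
    catalyst intermediate B ⇌ free catalyst + target (K = 1.40 M, k = 11200 /h)
    coupling partner + target → over-reaction product (k = 0.0207 /M/h)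

The largest single effect on target among those tested, though not the whole reason, is the falling back of catalyst intermediate A to substrate and free catalyst: the same flask without that return holds 0.269 M target instead of 0.194 M. Substrate in the flask, at 42.7%, stands beside dawn's 42.3%, read just after the matched time 3.88 d. Read at 40 h, the same flask has a matched time of 2.16 d, just past dawn's 2.00 d, where substrate read 59.6%, and the flask then holds 58.3% free substrate.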